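Ever­ything rests on opening the furan fused to ring B at O1–C2 and C3–C3a: C2 and C3 are an acetylene unit spanning the phenolic oxygen and the ring carbon beside it. A single Sonogashira coupling–cycloisomerisation of an ortho-iodophenol with trimethylsilylacetylene makes both bonds and the furan ring on an intact (2S)-flavanone. The precursor is a naringenin-derived flavanone whose 4'-hydroxyl is flanked by iodine (C3') and a prenyl group (C5'); ring A is masked as the 7-O-methoxymethyl ether and the 5-O-tert-butyl carbonate. C2 is carried unchanged from (2S)-naringenin, and iodine is put in before the prenyl alkene exists.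

Key step: step 8

Assumption: commercial (2S)-naringenin of high enantiomeric purity is the only source of C2; no step creates a stereocentre, and enantiomeric purity would be checked by chiral HPLC after steps 5, 7 and 8.

Design remarks:
- No error was found in the target structure; the planned product is the (2S) enantiomer.
- Ring A carries a 7-O-methoxymethyl ether and a 5-O-tert-butyl carbonate, not two acetals. A methoxymethyl ether on the chelated 5-OH of a flavanone would need a base strong enough to open ring C, whereas DMAP-catalysed acylation is mild. The carbonate also keeps the iodinating agent away from ring A.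
- Iodine is introduced before the O-alkylation/Claisen sequence, because an ortho-prenylphenol would undergo iodoetherification with an electrophilic iodine source.
- Both ring-A groups stay on until the furan exists, so that acid never meets a phenol ortho to the prenyl group.

Step 1
Reactants: 1 (2S)-naringenin
Product: 2 (2S)-5-hydroxy-2-(4-hydroxyphenyl)-7-(methoxymethoxy)chroman-4-one
Conditions: MOMCl (1.0 equiv), i-Pr2NEt (1.05 equiv), acetone, 0 °C
Reagents that add atoms: chloromethyl methyl ether, COCCl
Why: Williamson-type O-alkylation in which the 7-OH, para to the C4 carbonyl, is the most acidic phenol and the only one ionised by one equivalent of amine base, while the 5-OH is held in a hydrogen bond to C4=O, so O7 should be alkylated without touching C2.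

Step 2
Reactants: 2 (2S)-5-hydroxy-2-(4-hydroxyphenyl)-7-(methoxymethoxy)chroman-4-one
Product: 4 tert-butyl (2S)-2-[4-(tert-butyldimethylsilyloxy)phenyl]-7-(methoxymethoxy)-4-oxochroman-5-yl carbonate, via 4'-O-silyl ether 3 (not isolated)
Conditions: TBSCl, Et3N, DMAP (cat.), CH2Cl2, 0 °C → rt; then Boc2O, rt
Reagents that add atoms: tert-butyldimethylsilyl chloride, CC(C)(C)[Si](C)(C)Cl; di-tert-butyl dicarbonate, CC(C)(C)OC(=O)OC(=O)OC(C)(C)C
Why: Silyl ether formation at the only unchelated phenol (O4') followed in the same flask by DMAP-catalysed acylation of the chelated 5-OH to the aryl tert-butyl carbonate, both under weak amine base that should not open ring C.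

Step 3
Reactants: 4 tert-butyl (2S)-2-[4-(tert-butyldimethylsilyloxy)phenyl]-7-(methoxymethoxy)-4-oxochroman-5-yl carbonate
Product: 5 tert-butyl (2S)-2-(4-hydroxyphenyl)-7-(methoxymethoxy)-4-oxochroman-5-yl carbonate
Conditions: KHF2, MeOH, rt
Reagents that add atoms: none
Why: Fluoride-mediated cleavage of a phenolic silyl ether under weakly acidic conditions that should leave the aryl carbonate, the acetal and the flavanone untouched.

Step 4
Reactants: 5 tert-butyl (2S)-2-(4-hydroxyphenyl)-7-(methoxymethoxy)-4-oxochroman-5-yl carbonate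
Product: 6 tert-butyl (2S)-2-(4-hydroxy-3-iodophenyl)-7-(methoxymethoxy)-4-oxochroman-5-yl carbonate
Conditions: I(C5H5N)2BF4 (1.0 equiv), CH2Cl2, 0 °C
Reagents that add atoms: bis(pyridine)iodonium tetrafluoroborate, c1cc[n+](cc1)[I-][n+]1ccccc1.F[B-](F)(F)F
Why: Electrophilic aromatic iodination with a reagent that attacks free phenols without added acid but not aryl ethers or aryl carbonates, so one equivalent should iodinate ortho to the 4'-OH (para is blocked, the two ortho carbons are equivalent) and leave ring A alone.

Step 5
Reactants: 6 tert-butyl (2S)-2-(4-hydroxy-3-iodophenyl)-7-(methoxymethoxy)-4-oxochroman-5-yl carbonate; 7 3-chloro-3-methylbut-1-yne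
Product: 8 tert-butyl (2S)-2-[3-iodo-4-(2-methylbut-3-yn-2-yloxy)phenyl]-7-(methoxymethoxy)-4-oxochroman-5-yl carbonate
Conditions: DBU, CuCl2·2H2O (cat.), MeCN, 0 °C
Reagents that add atoms: none
Why: Copper-catalysed O-propargylation of a phenol with a tertiary propargylic chloride (through a copper allenylidene), which runs at 0 °C and so keeps the contact of the 4'-phenoxide flavanone with DBU short.

Step 6
Reactants: 8 tert-butyl (2S)-2-[3-iodo-4-(2-methylbut-3-yn-2-yloxy)phenyl]-7-(methoxymethoxy)-4-oxochroman-5-yl carbonate
Product: 9 tert-butyl (2S)-2-[3-iodo-4-(2-methylbut-3-en-2-yloxy)phenyl]-7-(methoxymethoxy)-4-oxochroman-5-yl carbonate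
Conditions: H2 (1 atm), Pd/CaCO3 poisoned with Pb(OAc)2, quinoline, EtOAc, rt
Reagents that add atoms: none
Why: Lindlar-type semihydrogenation of a terminal alkyne on lead-poisoned palladium, stopped after one equivalent of hydrogen, a surface that is normally too deactivated to hydrogenolyse an aryl iodide or reduce the ketone.

Step 7
Reactants: 9 tert-butyl (2S)-2-[3-iodo-4-(2-methylbut-3-en-2-yloxy)phenyl]-7-(methoxymethoxy)-4-oxochroman-5-yl carbonate
Product: 10 tert-butyl (2S)-2-[4-hydroxy-3-iodo-5-(3-methylbut-2-enyl)phenyl]-7-(methoxymethoxy)-4-oxochroman-5-yl carbonate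
Conditions: PhMe, 110 °C
Reagents that add atoms: none
Why: Aromatic Claisen rearrangement ([3,3]-sigmatropic shift) of the aryl 1,1-dimethylallyl ether, which can only end productively at the free ortho carbon C5' and after tautomerisation should give the 3-methylbut-2-enyl phenol under neutral conditions.

Step 8
Reactants: 10 tert-butyl (2S)-2-[4-hydroxy-3-iodo-5-(3-methylbut-2-enyl)phenyl]-7-(methoxymethoxy)-4-oxochroman-5-yl carbonate; 11 trimethylsilylacetylene
Product: 12 tert-butyl (2S)-7-(methoxymethoxy)-2-[7-(3-methylbut-2-enyl)-2-(trimethylsilyl)-1-benzofuran-5-yl]-4-oxochroman-5-yl carbonate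
Conditions: Pd(PPh3)2Cl2 (5 mol%), CuI (10 mol%), Et3N, DMF, degassed, rt → 45 °C
Reagents that add atoms: none
Why: Pd(PPh3)2Cl2 is reduced in the flask to zerovalent palladium, which inserts into the C3'–I bond; the copper acetylide formed from trimethylsilylacetylene, CuI and Et3N transmetalates, and reductive elimination joins the alkyne CH carbon to the ring (the future C3–C3a bond). The ortho-phenol(ate) then adds anti across the triple bond, activated by monovalent copper or divalent palladium, at the silyl-bearing carbon (O1–C2), and protodemetalation gives the aromatic furan. The closest known reaction type is the Sonogashira coupling–heteroannulation of ortho-iodophenols with terminal alkynes to 2-substituted benzofurans. The furan closes 5-endo-dig, the only mode open to an oxygen ortho to the alkyne, since the 4-exo alternative would give a strained oxete. No stereocentre is formed; the existing C2 centre has to survive, which the weak amine base, the 45 °C ceiling and the short life of the free 4'-phenoxide are meant to secure. Site selectivity rests on the single C–I bond, with the trisubstituted prenyl alkene, the aryl carbonate and the acetal expected to be inert to zerovalent palladium here.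

Step 9
Reactants: 12 tert-butyl (2S)-7-(methoxymethoxy)-2-[7-(3-methylbut-2-enyl)-2-(trimethylsilyl)-1-benzofuran-5-yl]-4-oxochroman-5-yl carbonate
Product: 14 (2S)-5,7-dihydroxy-2-[7-(3-methylbut-2-enyl)-1-benzofuran-5-yl]chroman-4-one, via silylated dihydroxyflavanone 13 (not isolated)
Conditions: 3 M aq. HCl, MeOH, 50 °C; then n-Bu4NF, THF, 0 °C → rt
Reagents that add atoms: none
Why: Acidic methanolysis should remove the methoxymethyl acetal and the tert-butyl carbonate without risk to C2 (the prenyl group now has no ortho hydroxyl to cyclise onto), and fluoride then cleaves the furan C2–Si bond by protodesilylation on a substrate whose 7-phenoxide disfavours opening of ring C, any desilylation already caused by the acid leading to the same target.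

Compound list
1 | (2S)-naringenin, (2S)-5,7-dihydroxy-2-(4-hydroxyphenyl)chroman-4-one | O=C1C[C@@H](c2ccc(O)cc2)Oc2cc(O)cc(O)c12 | starting material
2 | (2S)-5-hydroxy-2-(4-hydroxyphenyl)-7-(methoxymethoxy)chroman-4-one | Oc1ccc([C@@H]2CC(=O)c3c(O)cc(OCOC)cc3O2)cc1 | intermediate
3 | (2S)-2-[4-(tert-butyldimethylsilyloxy)phenyl]-5-hydroxy-7-(methoxymethoxy)chroman-4-one | CC(C)(C)[Si](C)(C)Oc1ccc([C@@H]2CC(=O)c3c(O)cc(OCOC)cc3O2)cc1 | intermediate
4 | tert-butyl (2S)-2-[4-(tert-butyldimethylsilyloxy)phenyl]-7-(methoxymethoxy)-4-oxochroman-5-yl carbonate | CC(C)(C)[Si](C)(C)Oc1ccc([C@@H]2CC(=O)c3c(OC(=O)OC(C)(C)C)cc(OCOC)cc3O2)cc1 | intermediate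
5 | tert-butyl (2S)-2-(4-hydroxyphenyl)-7-(methoxymethoxy)-4-oxochroman-5-yl carbonate | Oc1ccc([C@@H]2CC(=O)c3c(OC(=O)OC(C)(C)C)cc(OCOC)cc3O2)cc1 | intermediate
6 | tert-butyl (2S)-2-(4-hydroxy-3-iodophenyl)-7-(methoxymethoxy)-4-oxochroman-5-yl carbonate | Oc1ccc([C@@H]2CC(=O)c3c(OC(=O)OC(C)(C)C)cc(OCOC)cc3O2)cc1I | intermediate
7 | 3-chloro-3-methylbut-1-yne | CC(C)(Cl)C#C | starting material
8 | tert-butyl (2S)-2-[3-iodo-4-(2-methylbut-3-yn-2-yloxy)phenyl]-7-(methoxymethoxy)-4-oxochroman-5-yl carbonate | C#CC(C)(C)Oc1ccc([C@@H]2CC(=O)c3c(OC(=O)OC(C)(C)C)cc(OCOC)cc3O2)cc1I | intermediate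
9 | tert-butyl (2S)-2-[3-iodo-4-(2-methylbut-3-en-2-yloxy)phenyl]-7-(methoxymethoxy)-4-oxochroman-5-yl carbonate | C=CC(C)(C)Oc1ccc([C@@H]2CC(=O)c3c(OC(=O)OC(C)(C)C)cc(OCOC)cc3O2)cc1I | intermediate
10 | tert-butyl (2S)-2-[4-hydroxy-3-iodo-5-(3-methylbut-2-enyl)phenyl]-7-(methoxymethoxy)-4-oxochroman-5-yl carbonate | CC(C)=CCc1cc([C@@H]2CC(=O)c3c(OC(=O)OC(C)(C)C)cc(OCOC)cc3O2)cc(I)c1O | intermediate
11 | trimethylsilylacetylene | C#C[Si](C)(C)C | starting material
12 | tert-butyl (2S)-7-(methoxymethoxy)-2-[7-(3-methylbut-2-enyl)-2-(trimethylsilyl)-1-benzofuran-5-yl]-4-oxochroman-5-yl carbonate | CC(C)=CCc1cc([C@@H]2CC(=O)c3c(OC(=O)OC(C)(C)C)cc(OCOC)cc3O2)cc2cc([Si](C)(C)C)oc12 | intermediate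
13 | (2S)-5,7-dihydroxy-2-[7-(3-methylbut-2-enyl)-2-(trimethylsilyl)-1-benzofuran-5-yl]chroman-4-one | CC(C)=CCc1cc([C@@H]2CC(=O)c3c(O)cc(O)cc3O2)cc2cc([Si](C)(C)C)oc12 | intermediate
14 | (2S)-5,7-dihydroxy-2-[7-(3-methylbut-2-enyl)-1-benzofuran-5-yl]chroman-4-one | CC(C)=CCc1cc([C@@H]2CC(=O)c3c(O)cc(O)cc3O2)cc2ccoc12 | target

Total step count: 9
Longest linear sequence: 9 steps (1 → 14)

Steps most likely to fail

Step 8. The coupling may stop at the silylalkynyl phenol, and the 5-endo closure may need more heat or time than the C2 centre tolerates. Prolonged contact of the free 4'-phenoxide with amine invites reversible opening of ring C and loss of enantiomeric purity. The fallback sets out from 10 and comes back at 12. The coupling alone is run at room temperature (Pd(PPh3)2Cl2, CuI, Et3N, THF) and stopped at the ortho-alkynylphenol, tert-butyl (2S)-2-[4-hydroxy-3-(3-methylbut-2-enyl)-5-(trimethylsilylethynyl)phenyl]-7-(methoxymethoxy)-4-oxochroman-5-yl carbonate F1, which is isolated. It is then closed under neutral monovalent-gold catalysis (Ph3PAuCl/AgOTf, CH2Cl2, room temperature), a known base-free cycloisomerisation of ortho-alkynylphenols, to give 12.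

Step 6. Hydrogenolysis of the aryl C–I bond or over-reduction to the saturated ether may compete with semihydrogenation. The fallback sets out from 6 and comes back at 10, bypassing 8, 9 and any hydrogenation. Mitsunobu etherification of 6 with 3-methylbut-2-en-1-ol (PPh3, diisopropyl azodicarboxylate, THF, 0 °C) should give the prenyl ether, tert-butyl (2S)-2-[3-iodo-4-(3-methylbut-2-enyloxy)phenyl]-7-(methoxymethoxy)-4-oxochroman-5-yl carbonate F2. The known silicate-promoted 1,3-shift of aryl prenyl ethers (MgSiO3 (Florisil), PhMe, warm) then moves the prenyl group to the free ortho carbon to give 10.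

Step 5. O-Alkylation of the hindered, weakly nucleophilic iodophenoxide may be slow, so that long contact with DBU erodes the C2 configuration through reversible opening of ring C or attacks the aryl carbonate. The fallback sets out from 6 and comes back at 9. It is a palladium-catalysed allylic etherification (Tsuji–Trost O-alkylation) of the phenol with tert-butyl 2-methylbut-3-en-2-yl carbonate (Pd(PPh3)4 cat., THF, 0 °C). This needs no added base and should deliver the branched 1,1-dimethylallyl ether by attack at the more substituted allyl terminus. The alkyne stage is skipped and the detour creates no new compound (F0).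

Further compounds
F1 | step 8 | tert-butyl (2S)-2-[4-hydroxy-3-(3-methylbut-2-enyl)-5-(trimethylsilylethynyl)phenyl]-7-(methoxymethoxy)-4-oxochroman-5-yl carbonate | CC(C)=CCc1cc([C@@H]2CC(=O)c3c(OC(=O)OC(C)(C)C)cc(OCOC)cc3O2)cc(C#C[Si](C)(C)C)c1O
F2 | step 6 | tert-butyl (2S)-2-[3-iodo-4-(3-methylbut-2-enyloxy)phenyl]-7-(methoxymethoxy)-4-oxochroman-5-yl carbonate | CC(C)=CCOc1ccc([C@@H]2CC(=O)c3c(OC(=O)OC(C)(C)C)cc(OCOC)cc3O2)cc1I
F0 | step 5 | none | none
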